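What stands in this flask at 8.0 d, and is it still moving?

- why nothing more happens at 8.0 d, or that something still does (forward and back rates have come level / the incoming ligand has run out first / it is still moving / all of the starting complex has reacted)
- how much of the starting complex has reacted by 8.0 d
- how much complex with one exchanged there is at 8.0 d, in percent of the starting complex charged
- how much complex with two exchanged there is at 8.0 d, in percent of the starting complex charged

- violet: starting complex 0.44 M; incoming ligand 0.352 M; leaving ligand 0.44 M; the very flask that is asked about, followed so far
- flask: starting complex 0.44 M; incoming ligand 0.352 M; leaving ligand 0.440 M; time 8.0 d

violet run (percent of the starting complex charged)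

| time / d | starting complex / % | complex with one exchanged / % | complex with two exchanged / % |
|---|---|---|---|
| 0.625 | 13.0 | 5.6 | 8.7 |
| 1.25 | 6.9 | 2.7 | 4.6 |
| 2.08 | 3.3 | 2.9 | 3.9 |
| 2.50 | 3.6 | 1.6 | 4.0 |
| 3.00 | 3.2 | 1.9 | 3.3 |
| 4.00 | 3.0 | 1.9 | 3.5 |

(readings scatter by 0.5 percentage points)

- the analysis behind the earlier runs scatters by 0.5 percentage points, standard deviation
- what has gone from starting complex into another species counts as reacted, even if it can come back
- the reaction counts as stopped when no species that holds the starting complex changes by six tenths of a point or more over the second half of the time

In the violet flask, starting complex fell to half of its reading in 0.625 d, which is short against 8.0 d. From 2.50 d on it read 3.6%, 3.2% and 3.0%, with a scatter of 0.5 percentage points. I therefore took the flask as stopped and averaged those last readings: starting complex 3.27%, complex with one exchanged 1.80%, complex with two exchanged 3.60%. That left 91.3% of the charge in a form I could not read.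

Had the incoming ligand run out? I assumed one ligand per exchange and none in the unread form. The exchanged complexes then took 0.0396 M of the 0.352 M charged, so it had not run out, although at 0.352 M against 0.44 M of starting complex it was the limiting reagent by charge. That left [incoming ligand] at 0.312 M and [leaving ligand] at 0.480 M, and I concluded that forward and back rates had come level.

What does that balance hold constant? It holds the exchange quotient, [complex with one exchanged][leaving ligand]/([starting complex][incoming ligand]), which I read as 0.846. For 8.0 d I committed to the plateau: 96.7% reacted, with 1.80% and 3.60% of the two exchanged complexes.

The forecast read forward and back rates have come level, “with starting complex remaining and rates level”, and gave 96.8% reacted, 2% of complex with one exchanged and 3.6% of complex with two exchanged. The flask gave forward and back rates have come level, with 96.8% reacted, 1.89% and 3.14%.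

    starting complex ⇌ dormant form (K = 29.0, k = 0.00260 /min)
    complex with one exchanged + incoming ligand ⇌ leaving ligand + complex with two exchanged (K = 2.50, k = 0.0310 /M/min)
    starting complex + incoming ligand ⇌ leaving ligand + complex with one exchanged (K = 0.900, k = 0.0180 /M/min)

In this flask at 8.00 d, the first exchange relaxes with a half-life of 0.739 h, and the slowest mode of the whole flask has 0.465 d, both short against 8.0 d. The dormant form, the resting state, holds 91.8%, and my quotient with this flask's simulated amounts gives 1.78% of complex with one exchanged. In the neighbour flask charged with 1.1 M of leaving ligand, the quotient with the charges and my plateau starting complex gives 0.885%; that flask computes to 0.909%.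

The data were generated by integration with made-up constants; scatter was added.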